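The furanone is disconnected as an oxazole–alkyne Diels–Alder/retro-Diels–Alder retron: ring O1 with lactone carbon C2 and C5 comes from a 5-silyloxyoxazole, and C3=C4 with the bromine and the C1' side chain from an (R)-bromoalkynol. The carbonyl oxygen on C2 and the oxygen on C1' can share one silicon atom in a six-membered ring; this temporary diisopropylsilylene bridge makes the cycloaddition intramolecular and regiospecific. Heating the oxazolyl propargyl silyl ketal forges C2–C3 and C4–C5 in one operation, expels acetonitrile and leaves a silyloxyfuran, whose free C5 is then dibromomethylenated with CBr4. Fluoride removes the bridge and acetylation completes the target.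

Key step: step 5

Remark: atom labels used below are furanone O1, C2 (C=O), C3, C4 (C–Br), C5 (C=CBr2) and C1' (the acetoxy-bearing carbon), which is R in the given structure.

**Step 1**
Reactants: 1 butanoyl chloride; 2 bis(trimethylsilyl)acetylene
Product: 3 1-(trimethylsilyl)hex-1-yn-3-one
Conditions: AlCl3 (1.1 equiv), CH2Cl2, 0 °C; cold aq. HCl work-up
Reagents that add atoms: none
Why: Friedel–Crafts-type ipso-acylation of the alkynylsilane (β-silyl-stabilised vinyl cation, loss of Me3SiCl) should stop after one acylation because the ynone product is deactivated; no stereocentre is involved.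

**Step 2**
Reactants: 3 1-(trimethylsilyl)hex-1-yn-3-one
Product: 4 (3R)-1-(trimethylsilyl)hex-1-yn-3-ol
Conditions: Ru[(R,R)-TsDPEN](p-cymene) (0.5 mol %), i-PrOH, rt
Reagents that add atoms: none
Why: Noyori–Ikariya asymmetric transfer hydrogenation of an acetylenic ketone, in which the bifunctional Ru–H/N–H catalyst distinguishes the alkynyl from the n-propyl flank; the (R,R)-TsDPEN complex is expected, by analogy with its delivery of (R)-aryl and (R)-alkynyl carbinols, to set the 3R centre, the only stereocentre of the target.

**Step 3**
Reactants: 4 (3R)-1-(trimethylsilyl)hex-1-yn-3-ol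
Product: 5 (3R)-1-bromohex-1-yn-3-ol
Conditions: NBS (1.2 equiv), AgNO3 (10 mol %), acetone, rt, dark
Reagents that add atoms: N-bromosuccinimide, O=C1CCC(=O)N1Br
Why: Silver-catalysed bromodesilylation (the silver acetylide formed from the C–Si bond is brominated by NBS) should convert the alkynylsilane directly into the 1-bromoalkyne without touching the free secondary alcohol or its configuration.

**Step 4**
Reactants: 5 (3R)-1-bromohex-1-yn-3-ol; 6 N-formyl-DL-alanine
Product: 9 (R)-4-methyl-1,3-oxazol-5-yl 1-bromohex-1-yn-3-yl diisopropylsilyl ketal, via chlorosilyl ether 7 (not isolated), via azlactone 8 (not isolated)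
Conditions: (a) 5, i-Pr2SiCl2 (3 equiv), Et3N, DMAP (cat.), CH2Cl2, 0 °C, excess silane removed in vacuo; (b) 6, DCC, CH2Cl2, 0 °C, filter; (c) solutions of 7 and 8, Et3N, CH2Cl2, −20 °C to rt; filtered under argon and used crude
Reagents that add atoms: dichlorodiisopropylsilane, CC(C)[Si](Cl)(Cl)C(C)C
Why: Stepwise substitution at the hindered dichlorosilane should give the unsymmetrical silyl ketal: the secondary alcohol displaces the first chloride, and the azlactone from carbodiimide cyclodehydration of the N-formyl amino acid is deprotonated by Et3N to the aromatic oxazol-5-olate, which is silylated on oxygen (as in the O-acylation of azlactones that precedes a Steglich rearrangement); C1' is untouched and the azlactone C4 centre becomes sp2.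

**Step 5**
Reactants: 9 (R)-4-methyl-1,3-oxazol-5-yl 1-bromohex-1-yn-3-yl diisopropylsilyl ketal
Product: 11 (4R)-5-bromo-2,2-diisopropyl-4-propyl-4H-furo[2,3-d][1,3,2]dioxasiline (silylene-bridged 2-silyloxyfuran), via oxazole–alkyne cycloadduct 10 (not isolated)
Conditions: toluene (0.01 M), BHT (cat.), 120 °C, sealed tube, argon
Reagents that add atoms: none
Why: Intramolecular normal-demand [4+2] cycloaddition of the electron-rich 5-silyloxyoxazole (diene termini C2 and C5) onto the bromoalkyne should give the 7-oxa-2-azabicyclo[2.2.1]heptadiene 10, which aromatises by retro-[4+2] loss of acetonitrile (oxazole N3=C4–CH3); the closest known reaction type is the intramolecular oxazole–alkyne Diels–Alder/retro-Diels–Alder synthesis of 2-alkoxyfurans and butenolides (Kondrat'eva-type cycloaddition), here run through a temporary silicon tether. The furan ring closes through the two new C–C bonds (oxygenated oxazole C5, the future lactone carbon, to the alkyne carbon bearing C1'; oxazole C2–H, the future C5, to the bromine-bearing alkyne carbon), and the six-membered 1,3-dioxa-2-silinane closes in the same event as the fused ring of a type-1 intramolecular Diels–Alder reaction with a four-atom O–Si–O–C tether. No new stereocentre survives: both bridgehead centres of 10 are erased on cycloreversion, so either facial approach converges on 11, and the R carbinol carbon is a spectator whose C–O bond is locked in the silyl ketal. The step needs regioselectivity, which the tether enforces (the reverse orientation would require a bridged eight-membered ring), and it needs cycloaddition to outrun desilylation or silyl migration, for which the hindered diisopropylsilylene, the donor oxygen on the diene, the halogen-activated alkyne and dilute, neutral, anhydrous conditions are chosen.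

**Step 6**
Reactants: 11 (4R)-5-bromo-2,2-diisopropyl-4-propyl-4H-furo[2,3-d][1,3,2]dioxasiline; 12 tetrabromomethane
Product: 15 4-bromo-5-(dibromomethylidene)-3-[(1R)-1-hydroxybutyl]furan-2(5H)-one, via tribromomethyl butenolide 13 (not isolated), via bromosilyl ether 14 (not isolated)
Conditions: 12 (1.2 equiv), Ru(bpy)3Cl2 (1 mol %), blue LEDs, MeCN, rt; then i-Pr2NEt, 0 °C; then HF·pyridine, THF, 0 °C
Reagents that add atoms: none
Why: Photoredox Kharasch-type tribromomethylation, in which the electrophilic CBr3 radical should add to the free α-position C5 of the silyl dienol ether, oxidation of the adduct radical and attack of bromide on silicon unveil the C2 carbonyl and open the bridge at the furan oxygen, amine-induced E1cB loss of HBr from the C5–H/CBr3 pair gives the exocyclic dibromoalkene (symmetric terminus, so no E/Z issue, and the transient C5 centre is destroyed), and HF·pyridine cleaves the remaining Si–O bond without breaking the C1'–O bond.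

**Step 7**
Reactants: 15 4-bromo-5-(dibromomethylidene)-3-[(1R)-1-hydroxybutyl]furan-2(5H)-one
Product: 16 (1R)-1-[4-bromo-5-(dibromomethylidene)-2-oxo-2,5-dihydrofuran-3-yl]butyl acetate
Conditions: Ac2O, pyridine, CH2Cl2, 0 °C to rt
Reagents that add atoms: acetic anhydride, CC(=O)OC(C)=O
Why: Standard O-acetylation of the secondary allylic alcohol (no DMAP and low temperature to spare the electrophilic bromofuranone) should proceed with retention because the C1'–O bond is not broken.

**Compound list**
1 | butanoyl chloride | CCCC(Cl)=O | starting material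
2 | bis(trimethylsilyl)acetylene | C[Si](C)(C)C#C[Si](C)(C)C | starting material
3 | 1-(trimethylsilyl)hex-1-yn-3-one | CCCC(=O)C#C[Si](C)(C)C | intermediate
4 | (3R)-1-(trimethylsilyl)hex-1-yn-3-ol | CCC[C@@H](O)C#C[Si](C)(C)C | intermediate
5 | (3R)-1-bromohex-1-yn-3-ol | CCC[C@@H](O)C#CBr | intermediate
6 | N-formyl-DL-alanine (2-formamidopropanoic acid) | CC(NC=O)C(=O)O | starting material
7 | (R)-[(1-bromohex-1-yn-3-yl)oxy]chlorodiisopropylsilane (not isolated) | CCC[C@@H](O[Si](Cl)(C(C)C)C(C)C)C#CBr | intermediate
8 | 4-methyl-1,3-oxazol-5(4H)-one, racemic 2-unsubstituted azlactone (not isolated) | CC1N=COC1=O | intermediate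
9 | (R)-4-methyl-1,3-oxazol-5-yl 1-bromohex-1-yn-3-yl diisopropylsilyl ketal (oxazole 5-O–Si(i-Pr)2–O–CH(n-Pr)–C≡C–Br) | CCC[C@@H](O[Si](C(C)C)(C(C)C)Oc1ocnc1C)C#CBr | intermediate
10 | 7-oxa-2-azabicyclo[2.2.1]hepta-2,5-diene cycloadduct fused to the 1,3-dioxa-2-silinane, bridgehead epimers (not isolated) | CCC[C@H]1O[Si](C(C)C)(C(C)C)OC23OC(N=C2C)C(Br)=C13 | intermediate
11 | (4R)-5-bromo-2,2-diisopropyl-4-propyl-4H-furo[2,3-d][1,3,2]dioxasiline (furan 2-O and C1'-O bridged by Si(i-Pr)2; furan C4–Br, C5–H) | CCC[C@@H](O[Si]1(C(C)C)C(C)C)c2c(Br)coc2O1 | intermediate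
12 | tetrabromomethane | BrC(Br)(Br)Br | starting material
13 | 4-bromo-3-[(1R)-1-{[bromo(diisopropyl)silyl]oxy}butyl]-5-(tribromomethyl)furan-2(5H)-one, C5 epimers (not isolated) | CCC[C@@H](O[Si](Br)(C(C)C)C(C)C)C1=C(Br)C(C(Br)(Br)Br)OC1=O | intermediate
14 | 4-bromo-3-[(1R)-1-{[bromo(diisopropyl)silyl]oxy}butyl]-5-(dibromomethylidene)furan-2(5H)-one (not isolated) | CCC[C@@H](O[Si](Br)(C(C)C)C(C)C)C1=C(Br)C(=C(Br)Br)OC1=O | intermediate
15 | 4-bromo-5-(dibromomethylidene)-3-[(1R)-1-hydroxybutyl]furan-2(5H)-one | CCC[C@@H](O)C1=C(Br)C(=C(Br)Br)OC1=O | intermediate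
16 | (1R)-1-[4-bromo-5-(dibromomethylidene)-2-oxo-2,5-dihydrofuran-3-yl]butyl acetate | CCC[C@@H](OC(C)=O)C1=C(Br)C(=C(Br)Br)OC1=O | target

Total step count: 7. Longest linear sequence: 7 steps (steps 1 to 7; the azlactone branch is generated inside step 4).

**Steps most likely to fail**

1. Step 5 (key step). The non-activated bromoalkyne may add more slowly than the silyl ketal is lost through desilylation, O-to-C silyl migration or polymerisation at the temperature required. The fallback sets out from 3 and 8 and comes back at 11; it builds the ring intermolecularly from an acyl-activated alkyne and closes the silicon bridge afterwards under reagent control. Ynone 3 would be bromodesilylated (NBS, AgNO3 cat., acetone) to 1-bromohex-1-yn-3-one F1. Azlactone 8 would be O-silylated with chlorodiisopropylsilane (CC(C)[SiH](Cl)C(C)C) and Et3N to 5-[(diisopropylsilyl)oxy]-4-methyl-1,3-oxazole F2. F1 and F2 should combine in toluene at rt to 60 °C, the acyl-bearing alkyne carbon bonding to the oxygenated oxazole C5 (the usual orientation of 5-oxyoxazoles with acetylenic ketones), to the 7-oxa-2-azanorbornadiene cycloadduct F3. F3 loses acetonitrile to 1-{4-bromo-2-[(diisopropylsilyl)oxy]furan-3-yl}butan-1-one F4. Rh(I)/chiral bisphosphine-catalysed intramolecular asymmetric hydrosilylation of the ketone by the Si–H group (six-membered ring, catalyst enantiomer chosen for the R carbinol) would then give 11.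

2. Step 6. Polar bromine transfer from CBr4 to C5, or over-bromination, may compete with radical C–C bond formation. The fallback sets out from 11 and comes back at 15; it brings in the dibromomethylene carbon as the tribromomethyl anion. Dimethyldioxirane (acetone, −78 °C) should open the silyloxyfuran to the cyclic silyl ester aldehyde F5 (a 1,3-dioxa-2-silinan-4-one carrying an exocyclic bromo(formyl)methylidene group, formyl cis to the ester carbonyl). HF·pyridine would release 4-bromo-5-hydroxy-3-[(1R)-1-hydroxybutyl]furan-2(5H)-one F6 (lactol, C5 epimers). Tribromoacetic acid/sodium tribromoacetate in DMSO would add the tribromomethyl anion to the aldehyde tautomer with spontaneous relactonisation to 4-bromo-3-[(1R)-1-hydroxybutyl]-5-(tribromomethyl)furan-2(5H)-one F7. i-Pr2NEt would then eliminate HBr to give 15.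

3. Step 4. The 2-unsubstituted azlactone may oligomerise or silylate on C4 before the silyl ketal closes, and symmetrical silyl ketals may form by double substitution. The fallback sets out from 3 and comes back at 15; it gives up both the azlactone and the tether. Bromoynone F1 (from 3 as above) and commercially available 5-ethoxy-4-methyloxazole (CCOc1ocnc1C) should give, in toluene at 40–60 °C, the cycloadduct F8 and, after loss of acetonitrile, 1-(4-bromo-2-ethoxyfuran-3-yl)butan-1-one F9, with regiochemistry set by the acyl group. Photoredox tribromomethylation with 12 at C5 (the O-ethyl lactonium ion is dealkylated by bromide) would give 4-bromo-3-butanoyl-5-(tribromomethyl)furan-2(5H)-one F10. i-Pr2NEt would convert F10 into 4-bromo-3-butanoyl-5-(dibromomethylidene)furan-2(5H)-one F11. CBS reduction ((S)-Me-CBS, catecholborane, toluene, −78 °C, the tetrasubstituted furanone acting as the large group) would set the R carbinol and give 15.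

**Further compounds**
F1 | step 5 | 1-bromohex-1-yn-3-one | CCCC(=O)C#CBr
F2 | step 5 | 5-[(diisopropylsilyl)oxy]-4-methyl-1,3-oxazole | Cc1ncoc1O[SiH](C(C)C)C(C)C
F3 | step 5 | 7-oxa-2-azabicyclo[2.2.1]hepta-2,5-diene cycloadduct of F1 and F2 | CCCC(=O)C1=C(Br)C2OC1(O[SiH](C(C)C)C(C)C)C(C)=N2
F4 | step 5 | 1-{4-bromo-2-[(diisopropylsilyl)oxy]furan-3-yl}butan-1-one | CCCC(=O)c1c(Br)coc1O[SiH](C(C)C)C(C)C
F5 | step 6 | (6R)-5-[bromo(formyl)methylidene]-2,2-diisopropyl-6-propyl-1,3-dioxa-2-silinan-4-one, formyl cis to the ester carbonyl | O=C/C(Br)=C1\C(=O)O[Si](C(C)C)(C(C)C)O[C@@H]1CCC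
F6 | step 6 | 4-bromo-5-hydroxy-3-[(1R)-1-hydroxybutyl]furan-2(5H)-one | CCC[C@@H](O)C1=C(Br)C(O)OC1=O
F7 | step 6 | 4-bromo-3-[(1R)-1-hydroxybutyl]-5-(tribromomethyl)furan-2(5H)-one | CCC[C@@H](O)C1=C(Br)C(C(Br)(Br)Br)OC1=O
F8 | step 4 | 7-oxa-2-azabicyclo[2.2.1]hepta-2,5-diene cycloadduct of F1 and 5-ethoxy-4-methyloxazole | CCCC(=O)C1=C(Br)C2OC1(OCC)C(C)=N2
F9 | step 4 | 1-(4-bromo-2-ethoxyfuran-3-yl)butan-1-one | CCCC(=O)c1c(Br)coc1OCC
F10 | step 4 | 4-bromo-3-butanoyl-5-(tribromomethyl)furan-2(5H)-one | CCCC(=O)C1=C(Br)C(C(Br)(Br)Br)OC1=O
F11 | step 4 | 4-bromo-3-butanoyl-5-(dibromomethylidene)furan-2(5H)-one | CCCC(=O)C1=C(Br)C(=C(Br)Br)OC1=O
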